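## Retrosynthetic overview

1. Daucane numbering is used: C1 methyl-bearing fusion carbon, C2/C3 ring CH2, C4 isopropyl carbinol, C5 fusion CH, C6 ester-bearing carbon, C7 CH2, C8(Me)=C9, C10 CH2. The strategy rests on the seven-membered ring C1–C5–C6–C7–C8–C9–C10. Its carbons C7–C8–C9–C10–C1 are the five-carbon unit of a vinylcyclopropane (vinyl C7=C8, ring C9/C10/C1) and C5–C6 is a two-carbon alkyne unit. The skipped diene C5=C6 / C8=C9 around C7 is what a (5+2) adduct carries.
2. Teferin ⇒ jaeschkeanadiol 16 + silyl-protected vanillic acid 19 (C6–O acylation last). 16 ⇒ C6 ketone 15 (C4-OH-directed reduction) ⇒ C6 alkenylsilane 13 (C–Si oxidation, C5 set on protonation).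
3. 13 ⇒ 12 by cutting C1–C5 and C6–C7 (Rh-catalysed intramolecular (5+2)). The cyclopentane (through the C2–C3–C4 tether) and the cycloheptadiene form together.
4. 12 ⇒ isopropyl ketone 8 + silylacetylene 11 (C4–C5 bond). 8 ⇒ nerol, which supplies C1, its methyl, C2, C3, C4, the isopropyl group, C8 and C9 with the Z geometry that places vinyl and tether cis. C10 comes from CH2I2, the C8 methyl from MeLi, C7 from the Wittig reagent.
5. Ring order: cyclopropane (step 1), then cyclopentane and cycloheptadiene in one event (step 9), in which the cyclopropane is consumed.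

Key step: step 9

Assumption: the (4R,5R)-dioxaborolane is taken to deliver methylene to nerol with the same facial sense as to other allylic alcohols (carbinol-bearing ring carbon S). The salen enantiomer in step 8 is taken to be the one that adds to the Si face; its sense is fixed by a trial on 2-methylheptan-3-one and the mirror-image ligand is used if it is opposite.

## Route

Step 1
Reactants: 1 nerol
Product: 2 [(1S,2R)-2-methyl-2-(4-methylpent-3-en-1-yl)cyclopropyl]methanol
Conditions: Et2Zn, CH2I2, DME, (4R,5R)-2-butyl-N,N,N',N'-tetramethyl-1,3,2-dioxaborolane-4,5-dicarboxamide (1.2 equiv), CH2Cl2, −10 °C to rt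
Reagents that add atoms: diiodomethane, ICI
Why: Charette asymmetric Simmons–Smith cyclopropanation, in which the zinc alkoxide bound to the chiral dioxaborolane directs methylene to one face of the allylic alkene only (the remote prenyl alkene is untouched); the Z geometry puts CH2OH and the chain cis and the controller sets the quaternary carbon that becomes C1.

Step 2
Reactants: 2 [(1S,2R)-2-methyl-2-(4-methylpent-3-en-1-yl)cyclopropyl]methanol
Product: 4 (1S,2R)-2-methyl-2-(4-methylpent-3-en-1-yl)cyclopropane-1-carboxylic acid, via cyclopropanecarbaldehyde 3 (not isolated)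
Conditions: TEMPO (cat.), PhI(OAc)2 (2.2 equiv), MeCN/H2O 1:1, rt
Reagents that add atoms: water, O
Why: Oxoammonium (TEMPO/PhI(OAc)2) oxidation takes the primary alcohol through the aldehyde hydrate to the acid under near-neutral conditions that leave the trisubstituted alkene and the cis-cyclopropane configuration alone.

Step 3
Reactants: 4 (1S,2R)-2-methyl-2-(4-methylpent-3-en-1-yl)cyclopropane-1-carboxylic acid
Product: 5 1-[(1S,2R)-2-methyl-2-(4-methylpent-3-en-1-yl)cyclopropyl]ethan-1-one
Conditions: MeLi (2.2 equiv), Et2O, 0 °C to rt; inverse quench into cold 1 M HCl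
Reagents that add atoms: methyllithium, [Li]C
Why: Classical methyl ketone synthesis from a lithium carboxylate and methyllithium, in which the gem-diolate survives until the quench so that over-addition is avoided and the ring stereocentres are not touched.

Step 4
Reactants: 5 1-[(1S,2R)-2-methyl-2-(4-methylpent-3-en-1-yl)cyclopropyl]ethan-1-one
Product: 6 (1R,2R)-1-methyl-1-(4-methylpent-3-en-1-yl)-2-(prop-1-en-2-yl)cyclopropane
Conditions: Ph3PCH3Br, KOtBu, THF, 0 °C to rt
Reagents that add atoms: methyltriphenylphosphonium bromide, C[P+](c1ccccc1)(c1ccccc1)c1ccccc1.[Br-]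
Why: Wittig methylenation of the methyl ketone; enolisation of a cyclopropyl ketone toward the ring is strongly disfavoured, so the cis relationship of the new isopropenyl group and the chain is kept (the descriptor at the ring CH changes only through CIP priorities).

Step 5
Reactants: 6 (1R,2R)-1-methyl-1-(4-methylpent-3-en-1-yl)-2-(prop-1-en-2-yl)cyclopropane
Product: 7 2,2-dimethyl-3-{2-[(1R,2R)-1-methyl-2-(prop-1-en-2-yl)cyclopropyl]ethyl}oxirane (both epimers at the oxirane CH)
Conditions: mCPBA (1.0 equiv), NaHCO3, CH2Cl2, −20 to 0 °C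
Reagents that add atoms: meta-chloroperoxybenzoic acid, OOC(=O)c1cccc(Cl)c1
Why: Prilezhaev epoxidation is electrophilic and should select the trisubstituted prenyl alkene over the 1,1-disubstituted isopropenyl group, which is also shielded by the cis chain and the neighbouring quaternary carbon; the new stereocentre is erased in step 6.

Step 6
Reactants: 7 2,2-dimethyl-3-{2-[(1R,2R)-1-methyl-2-(prop-1-en-2-yl)cyclopropyl]ethyl}oxirane
Product: 8 2-methyl-5-[(1R,2R)-1-methyl-2-(prop-1-en-2-yl)cyclopropyl]pentan-3-one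
Conditions: BF3·OEt2 (0.3 equiv), CH2Cl2, −78 °C, short contact; Et3N quench
Reagents that add atoms: none
Why: Meinwald rearrangement, in which the Lewis acid opens the epoxide at its tertiary carbon and a 1,2-hydride shift from the adjacent CH gives the isopropyl ketone, the low temperature and short contact sparing the vinylcyclopropane.

Step 7
Reactants: 9 benzylchlorodimethylsilane; 10 ethynylmagnesium bromide
Product: 11 benzyl(ethynyl)dimethylsilane
Conditions: THF, 0 °C to rt (Grignard reagent in excess)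
Reagents that add atoms: none
Why: Nucleophilic substitution at silicon by the acetylide Grignard reagent, an excess of which suppresses bis-silylation.

Step 8
Reactants: 8 2-methyl-5-[(1R,2R)-1-methyl-2-(prop-1-en-2-yl)cyclopropyl]pentan-3-one; 11 benzyl(ethynyl)dimethylsilane
Product: 12 (3R)-1-[benzyl(dimethyl)silyl]-5-[(1R,2R)-1-methyl-2-(prop-1-en-2-yl)cyclopropyl]-3-(propan-2-yl)pent-1-yn-3-ol
Conditions: Me2Zn (3 equiv), 11 (3 equiv), (R,R)-N,N'-bis(3,5-di-tert-butylsalicylidene)-1,2-cyclohexanediamine (20 mol %), toluene, rt to 40 °C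
Reagents that add atoms: none
Why: Catalytic asymmetric alkynylzinc addition to a ketone (Zn(salen) type), in which the non-basic methylzinc acetylide adds without enolisation and the ligand directs it to the Si face (O > iPr > CH2) to give 3R; the remote cyclopropane exerts no bias and the ligand has to tell isopropyl from a primary chain, so any 3S epimer that cannot be removed here is removed after step 9, where the epimers are cis/trans isomers of a rigid bicycle.

Step 9
Reactants: 12 (3R)-1-[benzyl(dimethyl)silyl]-5-[(1R,2R)-1-methyl-2-(prop-1-en-2-yl)cyclopropyl]-3-(propan-2-yl)pent-1-yn-3-ol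
Product: 13 (3R,8aR)-4-[benzyl(dimethyl)silyl]-6,8a-dimethyl-3-(propan-2-yl)-1,2,3,5,8,8a-hexahydroazulen-3-ol (6-silyl-dauca-5,8-dien-4β-ol)
Conditions: [Rh(CO)2Cl]2 (5 mol %), ClCH2CH2Cl (0.02 M), 70 °C, N2
Reagents that add atoms: none
Why: Rh(I) binds the isopropenyl group and adds oxidatively into the adjacent C9–C1 cyclopropane bond to give a rhodacycle with a Rh–C1 σ bond and an allyl unit over C7–C8–C9; the tethered alkyne then inserts into Rh–C1 (C1–C5 bond) and reductive elimination joins C6 to the allyl terminus C7. The closest known reaction type is the Rh(I)-catalysed intramolecular (5+2) cycloaddition of vinylcyclopropanes that carry the 2π partner on the neighbouring ring carbon cis to the vinyl group (cis-2-ene-vinylcyclopropanes); the silylalkyne partner and the fully substituted inserting carbon go beyond the simplest cases of that class. The cyclopentane closes in the 5-exo-dig mode by carbometallation of the alkyne through the C2–C3–C4 tether, and the cycloheptadiene closes by C(sp2)–C(sp3) reductive elimination between C6 and C7 of an eight-membered rhodacycle, the cisoid allyl giving C8=C9 as the ring Z alkene. C1 is the only stereocentre carried through the event: oxidative addition and migratory insertion both proceed with retention at C1, so its configuration is the one fixed in step 1, C4 is a spectator and C9 becomes sp2. The step needs C6–C7 closure (5+2) rather than C6–C9 closure (3+2), which the cis placement of isopropenyl and tether secures, and opening of C9–C1 rather than C9–C10, which chelation of rhodium between the alkene and the tethered alkyne should secure; the temperature is kept below that of the thermal homodienyl 1,5-hydrogen shift of cis-alkyl vinylcyclopropanes.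

Step 10
Reactants: 13 (3R,8aR)-4-[benzyl(dimethyl)silyl]-6,8a-dimethyl-3-(propan-2-yl)-1,2,3,5,8,8a-hexahydroazulen-3-ol
Product: 15 (3R,3aR,8aR)-3-hydroxy-6,8a-dimethyl-3-(propan-2-yl)-2,3,3a,5,8,8a-hexahydroazulen-4(1H)-one, via oxasilole 14 (not isolated)
Conditions: TBAF, THF, 0 °C to rt; then KHCO3, 30% H2O2, MeOH/THF, rt to 40 °C
Reagents that add atoms: hydrogen peroxide, OO
Why: Tamao–Fleming oxidation of a benzyldimethylsilyl alkene, in which fluoride expels the benzyl group as toluene while the C4 alkoxide closes onto silicon, peroxide converts the activated C6–Si bond into the C6 enol, and the enol should settle under the bicarbonate conditions as the trans-fused ketone (5α-H), which holds C6 trans to the C4 isopropyl group and allows an O4–H···O=C6 hydrogen bond.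

Step 11
Reactants: 15 (3R,3aR,8aR)-3-hydroxy-6,8a-dimethyl-3-(propan-2-yl)-2,3,3a,5,8,8a-hexahydroazulen-4(1H)-one
Product: 16 (3R,3aS,4S,8aR)-6,8a-dimethyl-3-(propan-2-yl)-1,2,3,3a,4,5,8,8a-octahydroazulene-3,4-diol (jaeschkeanadiol)
Conditions: Me4NBH(OAc)3, MeCN/AcOH 1:1, −30 to −20 °C
Reagents that add atoms: none
Why: Evans–Saksena hydroxyl-directed reduction, in which the β-oriented C4–OH binds boron and delivers hydride within a six-membered transition state to the β face of the C6 carbonyl, giving the 6α-alcohol (1,3-anti diol).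

Step 12
Reactants: 17 vanillic acid
Product: 19 4-[(tert-butyldimethylsilyl)oxy]-3-methoxybenzoic acid, via bis-silyl derivative 18 (not isolated)
Conditions: TBSCl (2.5 equiv), imidazole, DMF, rt; then AcOH/THF/H2O, rt
Reagents that add atoms: tert-butyldimethylsilyl chloride, CC(C)(C)[Si](C)(C)Cl
Why: Silylation of phenol and acid followed by selective hydrolysis of the far more labile silyl ester, leaving the aryl silyl ether as phenol protection.

Step 13
Reactants: 16 (3R,3aS,4S,8aR)-6,8a-dimethyl-3-(propan-2-yl)-1,2,3,3a,4,5,8,8a-octahydroazulene-3,4-diol; 19 4-[(tert-butyldimethylsilyl)oxy]-3-methoxybenzoic acid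
Product: 20 (3R,3aS,4S,8aR)-3-hydroxy-6,8a-dimethyl-3-(propan-2-yl)-1,2,3,3a,4,5,8,8a-octahydroazulen-4-yl 4-[(tert-butyldimethylsilyl)oxy]-3-methoxybenzoate
Conditions: DCC, DMAP, CH2Cl2, rt
Reagents that add atoms: none
Why: Steglich esterification acylates the secondary C6 alcohol, while the tertiary C4 alcohol flanked by isopropyl is too hindered to react.

Step 14
Reactants: 20 (3R,3aS,4S,8aR)-3-hydroxy-6,8a-dimethyl-3-(propan-2-yl)-1,2,3,3a,4,5,8,8a-octahydroazulen-4-yl 4-[(tert-butyldimethylsilyl)oxy]-3-methoxybenzoate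
Product: 21 teferin
Conditions: TBAF (1.1 equiv), AcOH (1.1 equiv), THF, 0 °C
Reagents that add atoms: none
Why: Fluoride cleavage of the aryl silyl ether, buffered with acetic acid so that the benzoate ester and the tertiary alcohol are not affected.

## Compound list

1 | nerol | CC(C)=CCC/C(C)=C\CO | starting material
2 | [(1S,2R)-2-methyl-2-(4-methylpent-3-en-1-yl)cyclopropyl]methanol | OC[C@H]1C[C@@]1(C)CCC=C(C)C | intermediate
3 | (1S,2R)-2-methyl-2-(4-methylpent-3-en-1-yl)cyclopropane-1-carbaldehyde | O=C[C@H]1C[C@@]1(C)CCC=C(C)C | intermediate (not isolated)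
4 | (1S,2R)-2-methyl-2-(4-methylpent-3-en-1-yl)cyclopropane-1-carboxylic acid | OC(=O)[C@H]1C[C@@]1(C)CCC=C(C)C | intermediate
5 | 1-[(1S,2R)-2-methyl-2-(4-methylpent-3-en-1-yl)cyclopropyl]ethan-1-one | CC(=O)[C@H]1C[C@@]1(C)CCC=C(C)C | intermediate
6 | (1R,2R)-1-methyl-1-(4-methylpent-3-en-1-yl)-2-(prop-1-en-2-yl)cyclopropane | C=C(C)[C@H]1C[C@@]1(C)CCC=C(C)C | intermediate
7 | 2,2-dimethyl-3-{2-[(1R,2R)-1-methyl-2-(prop-1-en-2-yl)cyclopropyl]ethyl}oxirane (epimers at oxirane CH) | C=C(C)[C@H]1C[C@@]1(C)CCC2OC2(C)C | intermediate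
8 | 2-methyl-5-[(1R,2R)-1-methyl-2-(prop-1-en-2-yl)cyclopropyl]pentan-3-one | C=C(C)[C@H]1C[C@@]1(C)CCC(=O)C(C)C | intermediate
9 | benzylchlorodimethylsilane | C[Si](C)(Cl)Cc1ccccc1 | starting material
10 | ethynylmagnesium bromide | C#C[Mg]Br | starting material
11 | benzyl(ethynyl)dimethylsilane | C#C[Si](C)(C)Cc1ccccc1 | intermediate
12 | (3R)-1-[benzyl(dimethyl)silyl]-5-[(1R,2R)-1-methyl-2-(prop-1-en-2-yl)cyclopropyl]-3-(propan-2-yl)pent-1-yn-3-ol | C=C(C)[C@H]1C[C@@]1(C)CC[C@@](O)(C(C)C)C#C[Si](C)(C)Cc1ccccc1 | intermediate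
13 | (3R,8aR)-4-[benzyl(dimethyl)silyl]-6,8a-dimethyl-3-(propan-2-yl)-1,2,3,5,8,8a-hexahydroazulen-3-ol | C[Si](C)(Cc1ccccc1)C=1CC(C)=CC[C@@]2(C)CC[C@@](O)(C(C)C)C12 | intermediate
14 | oxasilole: Si,Si-dimethyl siloxane bridging O4 and C6 of 13 after loss of toluene | C[Si]1(C)O[C@@]2(C(C)C)CC[C@]3(C)CC=C(C)CC1=C23 | intermediate (not isolated)
15 | (3R,3aR,8aR)-3-hydroxy-6,8a-dimethyl-3-(propan-2-yl)-2,3,3a,5,8,8a-hexahydroazulen-4(1H)-one | O=C1CC(C)=CC[C@@]2(C)CC[C@@](O)(C(C)C)[C@H]12 | intermediate
16 | (3R,3aS,4S,8aR)-6,8a-dimethyl-3-(propan-2-yl)-1,2,3,3a,4,5,8,8a-octahydroazulene-3,4-diol (jaeschkeanadiol) | O[C@H]1CC(C)=CC[C@@]2(C)CC[C@@](O)(C(C)C)[C@H]12 | intermediate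
17 | vanillic acid | COc1cc(C(=O)O)ccc1O | starting material
18 | tert-butyldimethylsilyl 4-[(tert-butyldimethylsilyl)oxy]-3-methoxybenzoate | COc1cc(C(=O)O[Si](C)(C)C(C)(C)C)ccc1O[Si](C)(C)C(C)(C)C | intermediate (not isolated)
19 | 4-[(tert-butyldimethylsilyl)oxy]-3-methoxybenzoic acid | COc1cc(C(=O)O)ccc1O[Si](C)(C)C(C)(C)C | intermediate
20 | (3R,3aS,4S,8aR)-3-hydroxy-6,8a-dimethyl-3-(propan-2-yl)-1,2,3,3a,4,5,8,8a-octahydroazulen-4-yl 4-[(tert-butyldimethylsilyl)oxy]-3-methoxybenzoate | COc1cc(C(=O)O[C@H]2CC(C)=CC[C@@]3(C)CC[C@@](O)(C(C)C)[C@H]23)ccc1O[Si](C)(C)C(C)(C)C | intermediate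
21 | teferin | COc1cc(C(=O)O[C@H]2CC(C)=CC[C@@]3(C)CC[C@@](O)(C(C)C)[C@H]23)ccc1O | target

## Step count and risks

Total step count: 14. Longest linear sequence: 12 steps (steps 1–6, 8–11, 13, 14, from nerol).

**Step 9 (key step).** What may go wrong: oxidative addition has to occur at the more hindered C9–C1 bond, and the bulky silylalkyne has to insert into a tertiary alkyl–rhodium bond. Opening of the unhindered C9–C10 bond, β-hydride elimination to ring-opened dienes, or (3+2) closure may outrun the desired path.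

The fallback sets out from 12 and returns at 15. It replaces the alkyne by the alkene partner on which this cycloaddition mode was established, and takes both C5 and the C6 oxidation level out of the cycloaddition.
- Red-Al reduction of the propargylic alcohol 12 (trans-hydroalumination, then protonolysis) gives the (E)-vinylsilane F1.
- Rh(I)-catalysed (5+2) cycloaddition of this cis-2-ene-vinylcyclopropane should give the C6 alkylsilane F2, with C5 and C6 as formed.
- Tamao–Fleming oxidation of the C(sp3)–Si bond (TBAF, then H2O2/KHCO3) gives the diol F3.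
- Dess–Martin oxidation of the secondary C6 alcohol gives 15 and/or its C5 epimer F4, which brief base equilibration (DBU, CH2Cl2) converts to the trans-fused ketone 15.

**Step 8.** What may go wrong: weak facial discrimination between isopropyl and the primary chain, and slow addition of the zinc acetylide to a hindered ketone.

The fallback sets out from 7 and returns at 12. It sets C4 by Sharpless epoxidation of a geometrically defined allylic alcohol instead of by ketone addition.
- Periodic acid (THF/H2O, 0 °C) cleaves the epoxide 7 to the aldehyde F5.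
- The Ohira–Bestmann reagent (K2CO3, MeOH) gives the terminal alkyne F6.
- n-BuLi, then methyl chloroformate, gives the ynoate F7.
- syn-Carbocupration with the isopropyl cuprate (i-PrMgCl, CuBr·SMe2, THF, −78 °C, protonation cold) gives the (E)-enoate F8, with isopropyl and H cis.
- DIBAL-H gives the allylic alcohol F9.
- Sharpless asymmetric epoxidation (Ti(OiPr)4, D-(−)-diethyl tartrate, TBHP) gives the (2R,3R)-epoxy alcohol F10, which fixes C4 by reagent control.
- Appel chlorination (PPh3, CCl4) gives the epoxy chloride F11.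
- n-BuLi (3 equiv, THF, −40 °C) effects the double elimination to the tertiary propargylic alcohol F12 without touching the carbinol C–O bond.
- C-Silylation of the dianion of F12 (EtMgBr, 2 equiv, then 9) gives 12 as a single C4 epimer.

**Step 6.** What may go wrong: the cation formed at the tertiary epoxide carbon may be diverted (alkyl shift to an aldehyde, fluoride capture, elimination), and the acid may open the vinylcyclopropane.

The fallback sets out from 7 and returns at 8. No carbocation is involved.
- Diethylaluminium 2,2,6,6-tetramethylpiperidide (toluene, 0 °C) isomerises the epoxide 7 to the allylic alcohol F13 by syn-elimination from a methyl group.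
- Dess–Martin oxidation gives the enone F14.
- Conjugate reduction with Stryker's reagent ([(Ph3P)CuH]6, benzene/H2O) gives 8.

Further compounds

F1 | step 9 | (1E,3R)-1-[benzyl(dimethyl)silyl]-5-[(1R,2R)-1-methyl-2-(prop-1-en-2-yl)cyclopropyl]-3-(propan-2-yl)pent-1-en-3-ol | C=C(C)[C@H]1C[C@@]1(C)CC[C@@](O)(C(C)C)/C=C/[Si](C)(C)Cc1ccccc1
F2 | step 9 | (3R,8aR)-4-[benzyl(dimethyl)silyl]-6,8a-dimethyl-3-(propan-2-yl)-1,2,3,3a,4,5,8,8a-octahydroazulen-3-ol (C3a and C4 as formed) | C[Si](C)(Cc1ccccc1)C1CC(C)=CC[C@@]2(C)CC[C@@](O)(C(C)C)C12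
F3 | step 9 | (3R,8aR)-6,8a-dimethyl-3-(propan-2-yl)-1,2,3,3a,4,5,8,8a-octahydroazulene-3,4-diol (C3a and C4 as formed) | OC1CC(C)=CC[C@@]2(C)CC[C@@](O)(C(C)C)C12
F4 | step 9 | (3R,3aS,8aR)-3-hydroxy-6,8a-dimethyl-3-(propan-2-yl)-2,3,3a,5,8,8a-hexahydroazulen-4(1H)-one (C5 epimer of 15) | O=C1CC(C)=CC[C@@]2(C)CC[C@@](O)(C(C)C)[C@@H]12
F5 | step 8 | 3-[(1R,2R)-1-methyl-2-(prop-1-en-2-yl)cyclopropyl]propanal | C=C(C)[C@H]1C[C@@]1(C)CCC=O
F6 | step 8 | (1R,2R)-1-(but-3-yn-1-yl)-1-methyl-2-(prop-1-en-2-yl)cyclopropane | C=C(C)[C@H]1C[C@@]1(C)CCC#C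
F7 | step 8 | methyl 5-[(1R,2R)-1-methyl-2-(prop-1-en-2-yl)cyclopropyl]pent-2-ynoate | C=C(C)[C@H]1C[C@@]1(C)CCC#CC(=O)OC
F8 | step 8 | methyl (2E)-5-[(1R,2R)-1-methyl-2-(prop-1-en-2-yl)cyclopropyl]-3-(propan-2-yl)pent-2-enoate | C=C(C)[C@H]1C[C@@]1(C)CC/C(C(C)C)=C\C(=O)OC
F9 | step 8 | (2E)-5-[(1R,2R)-1-methyl-2-(prop-1-en-2-yl)cyclopropyl]-3-(propan-2-yl)pent-2-en-1-ol | C=C(C)[C@H]1C[C@@]1(C)CC/C(C(C)C)=C\CO
F10 | step 8 | [(2R,3R)-3-{2-[(1R,2R)-1-methyl-2-(prop-1-en-2-yl)cyclopropyl]ethyl}-3-(propan-2-yl)oxiran-2-yl]methanol | C=C(C)[C@H]1C[C@@]1(C)CC[C@]2(C(C)C)O[C@@H]2CO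
F11 | step 8 | (2S,3R)-2-(chloromethyl)-3-{2-[(1R,2R)-1-methyl-2-(prop-1-en-2-yl)cyclopropyl]ethyl}-3-(propan-2-yl)oxirane | C=C(C)[C@H]1C[C@@]1(C)CC[C@]2(C(C)C)O[C@@H]2CCl
F12 | step 8 | (3R)-5-[(1R,2R)-1-methyl-2-(prop-1-en-2-yl)cyclopropyl]-3-(propan-2-yl)pent-1-yn-3-ol | C=C(C)[C@H]1C[C@@]1(C)CC[C@@](O)(C(C)C)C#C
F13 | step 6 | 2-methyl-5-[(1R,2R)-1-methyl-2-(prop-1-en-2-yl)cyclopropyl]pent-1-en-3-ol (epimers at C3) | C=C(C)[C@H]1C[C@@]1(C)CCC(O)C(C)=C
F14 | step 6 | 2-methyl-5-[(1R,2R)-1-methyl-2-(prop-1-en-2-yl)cyclopropyl]pent-1-en-3-one | C=C(C)[C@H]1C[C@@]1(C)CCC(=O)C(C)=C
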